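## The problem

The target 14 is a trans-2-aryl-2,3-dihydrobenzofuran: a benzo ring fused to a dihydrofuran ring that carries a 4-hydroxyphenyl group on C2 and a carboxamide on C3, with an (E)-acrylamide on C5 of the benzo ring. Both amides come from the same amine, agmatine. The only stereocentres are the adjacent C2 and C3, both R and trans to each other. C3 is benzylic and α to a carbonyl group, so it equilibrates easily and the trans arrangement is the more stable one. A correctly set C2 can therefore hold or restore C3, but nothing in the molecule can set C2, whose absolute configuration must come from a reagent or catalyst. The same acidity is a liability: a C3 enolate can expel the ring oxygen from C2 and open the dihydrofuran, so strong base is excluded once the ring exists. The C2–O1 bond is a benzylic ether para to a phenol and may ionise in hot strong acid, the cinnamoyl alkene rules out hydrogenolysis, and the two guanidines are so basic and polar that they must stay masked until the last step. The enabling feature is that the O1–C2 bond and the C3–carboxyl bond flank the C2–C3 bond: O1, C2, C3 and the carboxyl carbon are the phenol oxygen and the alkene of an (E)-2-hydroxystilbene plus one molecule of CO, and the 4-oxyphenyl ring on C2 polarises that alkene in the sense the closure needs.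

## Retrosynthesis

Target 14 is traced first to its fully masked form 13, in which each guanidine carries two Boc groups and the phenol is a tert-butyl ether. The bonds cut are four N–CO2tBu bonds and one ArO–tBu bond. All five fall to the same acid, so the polar, basic functions appear only in the last operation, and 13 is a neutral compound that can be purified on silica. The forward step must leave the amides, the alkene and the C2–O1 bond untouched.

Compound 13 is cut at its two amide C–N bonds into diacid 8 and two molecules of di-Boc-agmatine 11. Because both carboxyl groups take the same amine, they need not be told apart, which is simpler than any stepwise amidation. Keeping the phenol of 8 as its tert-butyl ether removes O-acylation as a competing path. The forward reaction must acylate at the hindered C3 carboxyl without a base strong enough to remove the C3 proton. Amine 11 comes in one step from 1,4-diaminobutane 9 and the amidine-transfer reagent 10.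

Diacid 8 is traced to dimethyl ester 6. The C3 ester is a methyl ester because MeOH captures the acylpalladium in the key step; making the acrylate a methyl ester as well lets one operation free both acids while the phenol stays protected. Hydroxide is the obvious reagent but is the one most likely to open the ring through the C3 enolate, so the forward step is assigned to Me3SnOH, which passes through the stannyl ester 7.

Ester 6 is cut at O1–C2 and at the C3–carboxyl bond, which leads to the achiral 2-hydroxystilbene 5, CO and MeOH. Against a cut of C2–C3 or of benzo-ring bonds, this one removes the ring and both stereocentres in a single move. It leaves a flat precursor that already holds every carbon but one, with the C5 side chain in place and at the right oxidation level. The forward reaction must choose one face of the stilbene alkene, add oxygen and palladium anti, and insert CO faster than the C3–palladium intermediate loses the C2 hydrogen.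

Stilbene 5 is cut at the acrylate C=C bond into aldehyde 3 and the stabilised ylide 4, and 3 is cut at the aryl–vinyl bond into iodophenol 1 and styrene 2. A stabilised ylide needs no base and tolerates the free phenol. The Heck coupling comes first so that the aryl iodide meets only one alkene. All four starting materials are commercial.

## Roads not taken

Alternative 1: The benzo ring is cut at C3a–C7a, C4–C5 and C6–C7. This leads back to diyne A2, which has an ethynyl ether on the C2 oxygen and an ethynyl group on C3 of a preformed stereodiad, and to acetylene A3. In the forward sense RhCl(PPh3)3 would join the three alkynes in a [2+2+2] cyclotrimerisation and close the benzo and dihydrofuran rings together to give A1.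
- Merits: two rings form in one neutral step, the reaction type is known, and both stereocentres are set beforehand and are never at risk, because C3 carries a silyloxymethyl group and not a carbonyl.
- Weak points: A1 has a bare benzo ring. The C5 side chain would need a later halogenation para to O1, in competition with the equally activated 4-tert-butoxyphenyl ring, and then a Heck reaction. The C3 arm must be desilylated and oxidised through an epimerisable α-aryl aldehyde. The anti stereodiad of A2 needs its own asymmetric synthesis. A terminal ynol ether on a secondary benzylic oxygen is fragile and laborious to make, and A3 can trimerise with itself.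
- Comparison: the route would run to well over a dozen steps. The chosen plan cannot match the safety of stereocentres fixed before the ring forms. It offers instead a precursor two steps from commercial materials, both carboxyl groups at their final oxidation level, and seven steps in all.

Alternative 2: The cut is C2–C3 together with O1–C2, a [4+1] annulation. CsF would desilylate A5, the phenoxide would expel bromide to give ortho-quinone methide A6, and the ylide made from the chiral sulfonium salt A7 (or its antipode) with Cs2CO3 would add to the exocyclic carbon. The phenoxide would then displace the sulfide at C2 to give A4.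
- Merits: in precedent this road is better than the chosen one. Sulfur ylides and ortho-quinone methides are known to give trans-2,3-dihydrobenzofurans, and the trans relationship follows from the anti betaine and the SN2 closure. It is also convergent.
- Weak points: the chirality comes from a stoichiometric sulfide. A6, with an ester on its exocyclic carbon, is a very reactive acceptor that can dimerise or be trapped by fluoride or carbonate. The aryl acetate of A7 is exposed to those same bases, and once it is lost the 4-oxidobenzyl sulfonium can collapse to a para-quinone methide. A4 still lacks the side chain, so a Heck reaction at the bromide, acetate removal and ester hydrolysis follow, for about nine steps in total.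
- Comparison: the chosen plan offers a catalytic source of chirality, a precursor that already carries the acrylate, and two steps fewer. The price is a key step that is not yet known.

Alternative 3: The benzo ring is cut at C3a–C7a and C4–C5. Heating the pyrone A9 in an inert solvent would let its tethered terminal alkyne add across C3 and C6 of the 3-alkoxy-2-pyrone, closing the dihydrofuran ring, and decarboxylative aromatisation of the adduct would give A8.
- Merits: the tether fixes the regiochemistry of the benzo ring, no metal is needed, and the stereocentres are made beforehand.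
- Weak points: the C5 ester of A8 must be extended by two carbons (reduction to the aldehyde, then olefination), and the C3 silyloxymethyl arm must be oxidised to the acid. The three-atom tether calls for high temperature, at which the benzylic C2–O bond to a pyronyl oxygen, a good leaving group, may ionise and scramble C2. A9 itself needs the same separately made stereodiad as A2 and an O-alkylation of a 3-hydroxy-2-pyrone at a secondary benzylic centre.
- Comparison: this road is longer by roughly ten steps and uses only precedented reaction types, but its thermal step puts the C2 configuration at risk. The chosen plan makes both stereocentres and the ring in one low-temperature step and carries the right side chains from the start.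

Key step: step 3

Assumption: the sense of induction of the bisoxazoline cannot be predicted, so the route is written with Ph-box, 2,2'-isopropylidenebis(4-phenyl-2-oxazoline), standing for whichever antipode gives (2R,3R); target 14 is drawn as the free base and would be handled as its bis(trifluoroacetate).

Step 1
Reactants: 1 4-hydroxy-3-iodobenzaldehyde; 2 4-tert-butoxystyrene
Product: 3 (E)-3-[2-(4-tert-butoxyphenyl)ethenyl]-4-hydroxybenzaldehyde
Conditions: Pd(OAc)2 (3 mol %), P(o-tol)3 (6 mol %), Et3N, DMF, 90 °C
Reagents that add atoms: none
Why: Mizoroki–Heck reaction: zerovalent palladium inserts into the C–I bond of 1, the styrene inserts at its unsubstituted carbon and syn β-hydride elimination gives the E-stilbene. Iodophenols and styrenes are standard partners, and the aldehyde and the tert-butyl ether are inert to Et3N in DMF.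

Step 2
Reactants: 3 (E)-3-[2-(4-tert-butoxyphenyl)ethenyl]-4-hydroxybenzaldehyde; 4 methyl (triphenylphosphoranylidene)acetate
Product: 5 methyl (E)-3-{3-[(E)-2-(4-tert-butoxyphenyl)ethenyl]-4-hydroxyphenyl}prop-2-enoate
Conditions: toluene, 80 °C
Reagents that add atoms: none
Why: Wittig olefination with a stabilised ylide, which needs no added base, is routinely used on 4-hydroxybenzaldehydes and gives the E-acrylate.

Step 3
Reactants: 5 methyl (E)-3-{3-[(E)-2-(4-tert-butoxyphenyl)ethenyl]-4-hydroxyphenyl}prop-2-enoate
Product: 6 methyl (2R,3R)-2-(4-tert-butoxyphenyl)-5-[(E)-3-methoxy-3-oxoprop-1-enyl]-2,3-dihydro-1-benzofuran-3-carboxylate (trans)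
Conditions: Pd(OCOCF3)2 (10 mol %), Ph-box (12 mol %, the antipode that gives 6), p-benzoquinone (2 equiv), CO (5 atm), MeOH/CH2Cl2 1:1, 0 °C → rt
Reagents that add atoms: carbon monoxide, SMILES [C-]#[O+]; methanol, SMILES CO
Why: Proposed new method: divalent palladium bound to the bisoxazoline coordinates the electron-rich stilbene alkene of 5, the phenol oxygen attacks C2 anti to the metal, the C3–palladium bond inserts CO with retention, methanolysis of the acylpalladium releases 6, and p-benzoquinone returns zerovalent palladium to the divalent state. The closest known reaction types are the intramolecular alkoxycarbonylation of hydroxy alkenes by divalent palladium under CO in MeOH and the palladium-mediated oxidative cyclisation of 2-hydroxystilbenes to 2-arylbenzofurans, which passes through the same C3-palladated dihydrobenzofuran. The dihydrofuran ring closes by a 5-endo-trig oxypalladation, opened up by metal activation and by the 4-tert-butoxyphenyl ring, which stabilises positive charge at C2. C3 is set by the alkene face that the chiral palladium complex binds, and C2 follows from anti attack on the E-alkene, which places palladium, and after insertion with retention the ester, trans to the C2 aryl group. The step needs CO insertion to outrun β-hydride elimination of the syn C2–H, which CO pressure should secure by filling the vacant site on palladium. It also needs the metal to choose the stilbene alkene, which is secured because the acrylate alkene is electron-poor and has no nucleophile within reach. p-Benzoquinone is used as reoxidant in place of CuCl2 so that no HCl is formed that could cleave the tert-butyl ether.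

Step 4
Reactants: 6 methyl (2R,3R)-2-(4-tert-butoxyphenyl)-5-[(E)-3-methoxy-3-oxoprop-1-enyl]-2,3-dihydro-1-benzofuran-3-carboxylate
Product: 8 (2R,3R)-2-(4-tert-butoxyphenyl)-5-[(E)-2-carboxyethenyl]-2,3-dihydro-1-benzofuran-3-carboxylic acid, via bis(trimethylstannyl) ester 7 (not isolated)
Conditions: Me3SnOH (10 equiv), ClCH2CH2Cl, 80 °C; then 0.1 M HCl, EtOAc, 0 °C
Reagents that add atoms: trimethyltin hydroxide, SMILES C[Sn](C)(C)O
Why: Tin hydroxide ester hydrolysis is a near-neutral acyl substitution that spares base-sensitive α-centres, including 2,3-dihydrobenzofuran-3-carboxylates, so it should avoid the enolate that opens the ring under hydroxide. The aryl tert-butyl ether is stable to the reagent and to the brief cold acid wash that frees 8 from 7.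

Step 5
Reactants: 9 1,4-diaminobutane; 10 N,N'-bis(tert-butoxycarbonyl)-1H-pyrazole-1-carboxamidine
Product: 11 N-(4-aminobutyl)-N',N''-bis(tert-butoxycarbonyl)guanidine (di-Boc-agmatine)
Conditions: 9 (5 equiv), slow addition of 10, CH2Cl2, 0 °C → rt
Reagents that add atoms: none
Why: Amidine transfer from a pyrazole-1-carboxamidine to a primary amine is a standard guanidinylation. The excess of diamine ensures that only one nitrogen reacts, and the excess is removed with water.

Step 6
Reactants: 8 (2R,3R)-2-(4-tert-butoxyphenyl)-5-[(E)-2-carboxyethenyl]-2,3-dihydro-1-benzofuran-3-carboxylic acid; 11 di-Boc-agmatine (2.4 equiv)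
Product: 13 (2R,3R)-2-(4-tert-butoxyphenyl)-N-{4-[N',N''-bis(tert-butoxycarbonyl)guanidino]butyl}-5-[(E)-3-({4-[N',N''-bis(tert-butoxycarbonyl)guanidino]butyl}amino)-3-oxoprop-1-enyl]-2,3-dihydro-1-benzofuran-3-carboxamide, via bis(benzotriazol-1-yl) ester 12 (not isolated)
Conditions: N,N'-diisopropylcarbodiimide (DIC), 1-hydroxybenzotriazole (HOBt), DMF/CH2Cl2, 0 °C, 30 min; then 11, 0 °C → rt
Reagents that add atoms: none
Why: Carbodiimide/HOBt amide coupling of both carboxyl groups with the primary amine of 11. Activation without a tertiary amine keeps the C3 proton in place, the tert-butyl ether prevents O-acylation of the phenol, and C3 already sits in its more stable trans arrangement.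

Step 7
Reactants: 13 the tetra-Boc tert-butyl ether bis-amide
Product: 14 (2R,3R)-N-(4-guanidinobutyl)-5-{(E)-3-[(4-guanidinobutyl)amino]-3-oxoprop-1-enyl}-2-(4-hydroxyphenyl)-2,3-dihydro-1-benzofuran-3-carboxamide (target)
Conditions: TFA/CH2Cl2 1:1, H2O (5 %), 0 °C → rt; reversed-phase chromatography
Reagents that add atoms: none
Why: Acidolysis removes the four Boc groups and the aryl tert-butyl ether at once, with water as trap for the tert-butyl cations. The amides, the cinnamoyl alkene and the dihydrofuran ring, whose C2 cation is disfavoured by the neighbouring carboxamide, should survive at room temperature.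

Compound list

1 | 4-hydroxy-3-iodobenzaldehyde | O=Cc1ccc(O)c(I)c1 | starting material
2 | 4-tert-butoxystyrene | C=Cc1ccc(OC(C)(C)C)cc1 | starting material
3 | (E)-3-[2-(4-tert-butoxyphenyl)ethenyl]-4-hydroxybenzaldehyde | O=Cc1ccc(O)c(/C=C/c2ccc(OC(C)(C)C)cc2)c1 | intermediate
4 | methyl (triphenylphosphoranylidene)acetate | COC(=O)C=P(c1ccccc1)(c1ccccc1)c1ccccc1 | starting material
5 | methyl (E)-3-{3-[(E)-2-(4-tert-butoxyphenyl)ethenyl]-4-hydroxyphenyl}prop-2-enoate | COC(=O)/C=C/c1ccc(O)c(/C=C/c2ccc(OC(C)(C)C)cc2)c1 | intermediate
6 | methyl (2R,3R)-2-(4-tert-butoxyphenyl)-5-[(E)-3-methoxy-3-oxoprop-1-enyl]-2,3-dihydro-1-benzofuran-3-carboxylate | COC(=O)/C=C/c1ccc2c(c1)[C@@H](C(=O)OC)[C@H](c1ccc(OC(C)(C)C)cc1)O2 | intermediate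
7 | bis(trimethylstannyl) ester of diacid 8 (formed in the flask) | C[Sn](C)(C)OC(=O)/C=C/c1ccc2c(c1)[C@@H](C(=O)O[Sn](C)(C)C)[C@H](c1ccc(OC(C)(C)C)cc1)O2 | intermediate
8 | (2R,3R)-2-(4-tert-butoxyphenyl)-5-[(E)-2-carboxyethenyl]-2,3-dihydro-1-benzofuran-3-carboxylic acid | OC(=O)/C=C/c1ccc2c(c1)[C@@H](C(=O)O)[C@H](c1ccc(OC(C)(C)C)cc1)O2 | intermediate
9 | 1,4-diaminobutane | NCCCCN | starting material
10 | N,N'-bis(tert-butoxycarbonyl)-1H-pyrazole-1-carboxamidine | CC(C)(C)OC(=O)NC(=NC(=O)OC(C)(C)C)n1cccn1 | starting material
11 | N-(4-aminobutyl)-N',N''-bis(tert-butoxycarbonyl)guanidine | NCCCCNC(=NC(=O)OC(C)(C)C)NC(=O)OC(C)(C)C | intermediate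
12 | bis(benzotriazol-1-yl) ester of diacid 8 (formed in the flask) | O=C(On1nnc2ccccc12)/C=C/c3ccc4c(c3)[C@@H](C(=O)On5nnc6ccccc56)[C@H](c7ccc(OC(C)(C)C)cc7)O4 | intermediate
13 | tetra-Boc tert-butyl ether bis-amide (full name in step 6) | CC(C)(C)OC(=O)NC(=NC(=O)OC(C)(C)C)NCCCCNC(=O)/C=C/c1ccc2c(c1)[C@@H](C(=O)NCCCCNC(=NC(=O)OC(C)(C)C)NC(=O)OC(C)(C)C)[C@H](c1ccc(OC(C)(C)C)cc1)O2 | intermediate
14 | (2R,3R)-N-(4-guanidinobutyl)-5-{(E)-3-[(4-guanidinobutyl)amino]-3-oxoprop-1-enyl}-2-(4-hydroxyphenyl)-2,3-dihydro-1-benzofuran-3-carboxamide | NC(N)=NCCCCNC(=O)/C=C/c1ccc2c(c1)[C@@H](C(=O)NCCCCN=C(N)N)[C@H](c1ccc(O)cc1)O2 | target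

Total step count: 7. Longest linear sequence: 6 steps (steps 1, 2, 3, 4, 6 and 7); step 5 is a one-step side branch.

Steps least certain to work

Step 3 (key step, proposed new method). Most likely failures:
- β-hydride elimination of the C2 hydrogen may outrun CO insertion and drain the intermediate into the 2-arylbenzofuran.
- Facial selectivity at the alkene may be poor.
- The closure may leak through an open C2 benzylic cation and lose the trans relationship.
- The oxidant may be consumed in oxidative carbonylation of the solvent.

Fallback with known chemistry, setting out from 1 and returning at 6: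
- Mitsunobu etherification of 1 with commercial 4-tert-butoxybenzyl alcohol (PPh3, diisopropyl azodicarboxylate, THF) would give 4-[(4-tert-butoxyphenyl)methoxy]-3-iodobenzaldehyde F1.
- Wittig olefination with 4 would give methyl (E)-3-{4-[(4-tert-butoxyphenyl)methoxy]-3-iodophenyl}prop-2-enoate F2.
- Coupling of the aryl iodide with methyl diazoacetate (Pd(PPh3)4, Ag2CO3, Et3N, toluene, rt), which keeps the diazo group, would give methyl (E)-3-{4-[(4-tert-butoxyphenyl)methoxy]-3-(1-diazo-2-methoxy-2-oxoethyl)phenyl}prop-2-enoate F3.
- Rh2(S-PTTL)4, dirhodium tetrakis[N-phthaloyl-(S)-tert-leucinate], or its antipode, in toluene at −60 °C would insert the carbenoid into the benzylic ether C–H bond. This known cis-selective closure would give methyl (2R,3S)-2-(4-tert-butoxyphenyl)-5-[(E)-3-methoxy-3-oxoprop-1-enyl]-2,3-dihydro-1-benzofuran-3-carboxylate F4.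
- Catalytic NaOMe in MeOH at 0 °C would epimerise C3 to the trans ester 6.

Step 4. The conjugated ester may hydrolyse only slowly, and prolonged heating may still cause β-elimination of the ring oxygen at C3 and open the ring. The fallback avoids the acids altogether, sets out from 6 and returns at 14:
- AlMe3-promoted aminolysis of both methyl esters with commercial tert-butyl N-(4-aminobutyl)carbamate (toluene/CH2Cl2, 40 °C) would give tert-butyl N-{4-[(E)-3-{(2R,3R)-2-(4-tert-butoxyphenyl)-3-[4-(tert-butoxycarbonylamino)butylcarbamoyl]-2,3-dihydro-1-benzofuran-5-yl}prop-2-enoylamino]butyl}carbamate F5.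
- TFA would remove both carbamates and the tert-butyl ether to give (2R,3R)-N-(4-aminobutyl)-5-[(E)-3-(4-aminobutylamino)-3-oxoprop-1-enyl]-2-(4-hydroxyphenyl)-2,3-dihydro-1-benzofuran-3-carboxamide F6.
- 1H-Pyrazole-1-carboxamidine hydrochloride with iPr2NEt in DMF would convert both primary amines into guanidines and give 14.

Step 6. Slow acylation of the bulky amine at the hindered C3 carboxyl would leave the activated C3 ester standing, which invites loss of the C3 proton and opening of the ring, or rearrangement to the N-acylurea. The fallback uses an isolated active ester and the small, unprotected amine, sets out from 8 and returns at 14: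
- DIC and N-hydroxysuccinimide would give bis(2,5-dioxopyrrolidin-1-yl) (2R,3R)-2-(4-tert-butoxyphenyl)-5-[(E)-2-carboxyethenyl]-2,3-dihydro-1-benzofuran-3-carboxylate F7.
- Commercial agmatine sulfate in DMF/aqueous NaHCO3 would give (2R,3R)-2-(4-tert-butoxyphenyl)-N-(4-guanidinobutyl)-5-{(E)-3-[(4-guanidinobutyl)amino]-3-oxoprop-1-enyl}-2,3-dihydro-1-benzofuran-3-carboxamide F8.
- TFA would remove the tert-butyl ether and give 14.

Step 1. The electron-rich styrene may be arylated in part at its internal carbon, and the phenoxide may slow the catalyst. The fallback fixes the regiochemistry in the coupling partner, sets out from 2 and 1 and returns at 3: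
- Cross-metathesis of 2 with vinylboronic acid pinacol ester (second-generation Grubbs catalyst, CH2Cl2, 40 °C) would give (E)-2-[2-(4-tert-butoxyphenyl)ethenyl]-4,4,5,5-tetramethyl-1,3,2-dioxaborolane F9.
- Suzuki–Miyaura coupling with 1 (Pd(PPh3)4, K2CO3, dioxane/H2O, 80 °C) would give 3.

Further compounds

F1 | step 3 | 4-[(4-tert-butoxyphenyl)methoxy]-3-iodobenzaldehyde | O=Cc1ccc(OCc2ccc(OC(C)(C)C)cc2)c(I)c1
F2 | step 3 | methyl (E)-3-{4-[(4-tert-butoxyphenyl)methoxy]-3-iodophenyl}prop-2-enoate | COC(=O)/C=C/c1ccc(OCc2ccc(OC(C)(C)C)cc2)c(I)c1
F3 | step 3 | methyl (E)-3-{4-[(4-tert-butoxyphenyl)methoxy]-3-(1-diazo-2-methoxy-2-oxoethyl)phenyl}prop-2-enoate | COC(=O)/C=C/c1ccc(OCc2ccc(OC(C)(C)C)cc2)c(C(=[N+]=[N-])C(=O)OC)c1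
F4 | step 3 | methyl (2R,3S)-2-(4-tert-butoxyphenyl)-5-[(E)-3-methoxy-3-oxoprop-1-enyl]-2,3-dihydro-1-benzofuran-3-carboxylate (cis) | COC(=O)/C=C/c1ccc2c(c1)[C@H](C(=O)OC)[C@H](c1ccc(OC(C)(C)C)cc1)O2
F5 | step 4 | tert-butyl N-{4-[(E)-3-{(2R,3R)-2-(4-tert-butoxyphenyl)-3-[4-(tert-butoxycarbonylamino)butylcarbamoyl]-2,3-dihydro-1-benzofuran-5-yl}prop-2-enoylamino]butyl}carbamate | CC(C)(C)OC(=O)NCCCCNC(=O)/C=C/c1ccc2c(c1)[C@@H](C(=O)NCCCCNC(=O)OC(C)(C)C)[C@H](c1ccc(OC(C)(C)C)cc1)O2
F6 | step 4 | (2R,3R)-N-(4-aminobutyl)-5-[(E)-3-(4-aminobutylamino)-3-oxoprop-1-enyl]-2-(4-hydroxyphenyl)-2,3-dihydro-1-benzofuran-3-carboxamide | NCCCCNC(=O)/C=C/c1ccc2c(c1)[C@@H](C(=O)NCCCCN)[C@H](c1ccc(O)cc1)O2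
F7 | step 6 | bis(2,5-dioxopyrrolidin-1-yl) (2R,3R)-2-(4-tert-butoxyphenyl)-5-[(E)-2-carboxyethenyl]-2,3-dihydro-1-benzofuran-3-carboxylate | O=C(ON1C(=O)CCC1=O)/C=C/c2ccc3c(c2)[C@@H](C(=O)ON4C(=O)CCC4=O)[C@H](c5ccc(OC(C)(C)C)cc5)O3
F8 | step 6 | (2R,3R)-2-(4-tert-butoxyphenyl)-N-(4-guanidinobutyl)-5-{(E)-3-[(4-guanidinobutyl)amino]-3-oxoprop-1-enyl}-2,3-dihydro-1-benzofuran-3-carboxamide | NC(N)=NCCCCNC(=O)/C=C/c1ccc2c(c1)[C@@H](C(=O)NCCCCN=C(N)N)[C@H](c1ccc(OC(C)(C)C)cc1)O2
F9 | step 1 | (E)-2-[2-(4-tert-butoxyphenyl)ethenyl]-4,4,5,5-tetramethyl-1,3,2-dioxaborolane | CC(C)(C)Oc1ccc(/C=C/B2OC(C)(C)C(C)(C)O2)cc1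
A1 | alternative 1 | (2R,3S)-2-(4-tert-butoxyphenyl)-3-(tert-butyldimethylsilyloxymethyl)-2,3-dihydrobenzofuran | c1ccc2c(c1)[C@@H](CO[Si](C)(C)C(C)(C)C)[C@H](c1ccc(OC(C)(C)C)cc1)O2
A2 | alternative 1 | tert-butyl{[(2S,3R)-3-(4-tert-butoxyphenyl)-2-ethynyl-3-(ethynyloxy)propyl]oxy}dimethylsilane | C#C[C@@H](CO[Si](C)(C)C(C)(C)C)[C@H](c1ccc(OC(C)(C)C)cc1)OC#C
A3 | alternative 1 | acetylene | C#C
A4 | alternative 2 | methyl (2R,3R)-2-(4-acetoxyphenyl)-5-bromo-2,3-dihydrobenzofuran-3-carboxylate | Brc1ccc2c(c1)[C@@H](C(=O)OC)[C@H](c1ccc(OC(C)=O)cc1)O2
A5 | alternative 2 | methyl 2-bromo-2-[5-bromo-2-(tert-butyldimethylsilyloxy)phenyl]acetate | COC(=O)C(Br)c1cc(Br)ccc1O[Si](C)(C)C(C)(C)C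
A6 | alternative 2 | methyl 2-(3-bromo-6-oxocyclohexa-2,4-dien-1-ylidene)acetate | O=C1C=CC(Br)=CC1=CC(=O)OC
A7 | alternative 2 | (2R,5R)-1-(4-acetoxybenzyl)-2,5-dimethylthiolan-1-ium tetrafluoroborate | C[C@@H]1CC[C@@H](C)[S+]1Cc1ccc(OC(C)=O)cc1.F[B-](F)(F)F
A8 | alternative 3 | methyl (2R,3S)-3-(tert-butyldimethylsilyloxymethyl)-2-[4-(pivaloyloxy)phenyl]-2,3-dihydrobenzofuran-5-carboxylate | COC(=O)c1ccc2c(c1)[C@@H](CO[Si](C)(C)C(C)(C)C)[C@H](c1ccc(OC(=O)C(C)(C)C)cc1)O2
A9 | alternative 3 | methyl 5-{(1R,2S)-2-[(tert-butyldimethylsilyloxy)methyl]-1-[4-(pivaloyloxy)phenyl]but-3-yn-1-yloxy}-6-oxo-6H-pyran-2-carboxylate | COC(=O)C1=CC=C(O[C@@H](c2ccc(OC(=O)C(C)(C)C)cc2)[C@H](CO[Si](C)(C)C(C)(C)C)C#C)C(=O)O1
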